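**Plan**
- Retrosynthesis: cut the benzyl ester C–O bond last. Then cut ring A at C1–C2 and C5–C6 (cycloaddition/aromatisation). Then cut the ArO–CH2 bond of a 4-aryloxyacetoacetate. On ring B cut C–CO2Me (carbonylation), C–Bu (Grignard) and C–Br.
- Enabling feature: ring A carries oxygen at C2, C4 and C5 (C5 is the aryl ether) and adjacent carbon substituents at C1 (carboxyl) and C6 (pentyl). C2–C5 with their three oxygens map onto a 4-aryloxy-1-methoxy-1,3-bis(silyloxy)buta-1,3-diene; C1/C6 map onto oct-2-ynoate.
- Forward: ring B is elaborated from a bought arene (Br, Bu, oxidation, CO2Me, selective O-demethylation), tied through its phenol oxygen to the C4 keto ester and silylated to the diene. Ring A is then built de novo, and debenzylation finishes.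
- The ring-B ketone travels through the key step as its trimethylsilyl enol ether, made by the same reagent that makes the diene and lost in the same acidic work-up.
- Stereochemistry: the target has no stereocentre. Only the diene geometry (aryloxy anti to the chain, 1Z) matters; it comes from the enol silylation. The carbinol centre of the Grignard adduct and the two sp3 centres of the cycloadduct are erased.

Key step: step 9

Remark: the target SMILES contains no stereocentre and no stereogenic double bond, so "single enantiomer" is taken to mean the one achiral compound as drawn.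

**Route**

Step 1
Reactants: 1 3,5-dimethoxybenzaldehyde
Product: 2 2-bromo-3,5-dimethoxybenzaldehyde
Conditions: NBS, MeCN, 0 °C to rt
Reagents that add atoms: N-bromosuccinimide, O=C1CCC(=O)N1Br
Why: Electrophilic aromatic bromination; C2 is activated ortho/para by both methoxy groups and is less hindered than C4 between them, and the symmetry of 1 makes C2 and C6 equivalent, so one monobromide is expected.

Step 2
Reactants: 2 2-bromo-3,5-dimethoxybenzaldehyde
Product: 3 1-(2-bromo-3,5-dimethoxyphenyl)pentan-1-ol (racemic)
Conditions: n-BuMgCl, THF, −78 to 0 °C; aq. NH4Cl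
Reagents that add atoms: butylmagnesium chloride, CCCC[Mg]Cl
Why: Grignard addition to the aldehyde at low temperature, where the aryl bromide does not exchange; the carbinol centre forms racemic and is removed in step 3.

Step 3
Reactants: 3 1-(2-bromo-3,5-dimethoxyphenyl)pentan-1-ol
Product: 4 1-(2-bromo-3,5-dimethoxyphenyl)pentan-1-one
Conditions: Dess–Martin periodinane, CH2Cl2, rt
Reagents that add atoms: none
Why: Dess–Martin oxidation of a secondary benzylic alcohol to the aryl ketone under neutral conditions that leave the aryl bromide and the methyl ethers untouched.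

Step 4
Reactants: 4 1-(2-bromo-3,5-dimethoxyphenyl)pentan-1-one
Product: 5 methyl 2,4-dimethoxy-6-pentanoylbenzoate
Conditions: CO (1 atm), Pd(OAc)2 (cat.), Xantphos (cat.), Et3N, MeOH/PhMe, 90 °C
Reagents that add atoms: carbon monoxide, [C-]#[O+]; methanol, CO
Why: Palladium-catalysed methoxycarbonylation (oxidative addition, CO insertion, methanolysis of the acylpalladium) with a wide-bite-angle ligand suited to ortho-substituted aryl bromides; it is run on the ketone because alcohol 3 would close to a phthalide.

Step 5
Reactants: 5 methyl 2,4-dimethoxy-6-pentanoylbenzoate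
Product: 6 methyl 2-hydroxy-4-methoxy-6-pentanoylbenzoate
Conditions: BCl3, CH2Cl2, −78 to 0 °C; H2O
Reagents that add atoms: none
Why: Chelation-controlled aryl methyl ether cleavage; boron bound to the ester carbonyl reaches only the ortho methoxy group, and the other methoxy group has no neighbouring carbonyl.

Step 6
Reactants: 6 methyl 2-hydroxy-4-methoxy-6-pentanoylbenzoate; 7 methyl 4-chloro-3-oxobutanoate (methyl 4-chloroacetoacetate)
Product: 8 methyl 4-methoxy-2-(4-methoxy-2,4-dioxobutoxy)-6-pentanoylbenzoate
Conditions: K2CO3, DMF, 0 °C to rt, slow addition of 7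
Reagents that add atoms: none
Why: Williamson-type SN2 displacement of the primary α-keto chloride by the phenoxide; carbonate deprotonates the phenol and the β-keto ester but not the aryl ketone, so Dieckmann closures onto the ring-B ester are not expected.

Step 7
Reactants: 8 methyl 4-methoxy-2-(4-methoxy-2,4-dioxobutoxy)-6-pentanoylbenzoate
Product: 9 methyl 4-methoxy-2-{[(1Z)-4-methoxy-2,4-bis(trimethylsilyloxy)buta-1,3-dien-1-yl]oxy}-6-[1-(trimethylsilyloxy)pent-1-en-1-yl]benzoate (ketene-acetal and ring-B enol-ether geometries immaterial; used crude)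
Conditions: TMSOTf (3.5 equiv), Et3N (4.5 equiv), Et2O, 0 °C to rt; removal of the ammonium salt under argon
Reagents that add atoms: trimethylsilyl trifluoromethanesulfonate, C[Si](C)(C)OS(=O)(=O)C(F)(F)F
Why: Soft enolisation with silyl triflate and amine silylates the β-keto ester twice (enol oxygen, then γ-deprotonation of the triflate-activated silyloxy-enoate) and turns the ring-B ketone into its silyl enol ether as in situ protection; no free enolate is formed that could attack the ortho ester, and the aryloxy group is expected cis to the 2-silyloxy group (1Z) on steric grounds.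

Step 8
Reactants: 10 oct-2-ynoic acid
Product: 11 benzyl oct-2-ynoate
Conditions: BnBr, K2CO3, DMF, rt
Reagents that add atoms: benzyl bromide, BrCc1ccccc1
Why: SN2 O-alkylation of the carboxylate, which avoids activating the acid next to the conjugate-acceptor triple bond.

Step 9
Reactants: 9 methyl 4-methoxy-2-{[(1Z)-4-methoxy-2,4-bis(trimethylsilyloxy)buta-1,3-dien-1-yl]oxy}-6-[1-(trimethylsilyloxy)pent-1-en-1-yl]benzoate; 11 benzyl oct-2-ynoate
Product: 13 benzyl 2,4-dihydroxy-5-[5-methoxy-2-(methoxycarbonyl)-3-pentanoylphenoxy]-6-pentylbenzoate, via cyclohexa-1,4-diene cycloadduct 12 (not isolated)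
Conditions: 11 (3 equiv), PhMe (concentrated), 120 °C, sealed tube; then 1 M HCl, THF, rt
Reagents that add atoms: none
Why: The diene, raised in energy by oxygen donors at C1 and C3, adds to the electron-poor triple bond of 11 in a normal-demand, concerted but asynchronous [4+2] cycloaddition; the closest known reaction type is the Diels–Alder/aromatisation of 1-alkoxy-1,3-bis(silyloxy)buta-1,3-dienes with acetylenic esters to give resorcylates. Ring A closes as a six-membered carbocycle in one intermolecular [4+2] event that forms C5–C6 and C1–C2 (ring-A numbering) and gives cyclohexa-1,4-diene 12. The only selectivity needed is regiochemical: the aryloxy-bearing diene terminus has the largest HOMO coefficient, because the ketene acetal and the 3-silyloxy group both push density onto it, and it bonds to the pentyl-bearing β-carbon of the ynoate, placing pentyl next to the aryl ether and the ester next to the future C2 hydroxyl. In 12 the only hydrogen on a ring sp3 carbon sits at the aryloxy carbon, so acid can aromatise only by expelling methanol from the mixed ketal carbon and enolising; the aryloxy group cannot be lost. The two sp3 centres of 12 are transient, no stereocentre survives, and the same aqueous acid removes all three trimethylsilyl groups, returning the ring-B ketone from its spectator silyl enol ether.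

Step 10
Reactants: 13 benzyl 2,4-dihydroxy-5-[5-methoxy-2-(methoxycarbonyl)-3-pentanoylphenoxy]-6-pentylbenzoate
Product: 14 2,4-dihydroxy-5-[5-methoxy-2-(methoxycarbonyl)-3-pentanoylphenoxy]-6-pentylbenzoic acid (CNP0262789.0)
Conditions: H2 (1 atm), 10% Pd/C, EtOAc, rt
Reagents that add atoms: none
Why: Hydrogenolysis of the benzyl ester O–CH2 bond over palladium under neutral conditions at room temperature, faster than reduction of the hindered aryl ketone and mild enough to avoid decarboxylation of the resorcylic acid; the methyl ester and diaryl ether are inert.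

**Compound list**
1 | 3,5-dimethoxybenzaldehyde | COc1cc(OC)cc(C=O)c1 | starting material
2 | 2-bromo-3,5-dimethoxybenzaldehyde | COc1cc(OC)c(Br)c(C=O)c1 | intermediate
3 | 1-(2-bromo-3,5-dimethoxyphenyl)pentan-1-ol (racemic) | CCCCC(O)c1cc(OC)cc(OC)c1Br | intermediate
4 | 1-(2-bromo-3,5-dimethoxyphenyl)pentan-1-one | CCCCC(=O)c1cc(OC)cc(OC)c1Br | intermediate
5 | methyl 2,4-dimethoxy-6-pentanoylbenzoate | CCCCC(=O)c1cc(OC)cc(OC)c1C(=O)OC | intermediate
6 | methyl 2-hydroxy-4-methoxy-6-pentanoylbenzoate | CCCCC(=O)c1cc(OC)cc(O)c1C(=O)OC | intermediate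
7 | methyl 4-chloro-3-oxobutanoate | COC(=O)CC(=O)CCl | starting material
8 | methyl 4-methoxy-2-(4-methoxy-2,4-dioxobutoxy)-6-pentanoylbenzoate | CCCCC(=O)c1cc(OC)cc(OCC(=O)CC(=O)OC)c1C(=O)OC | intermediate
9 | methyl 4-methoxy-2-{[(1Z)-4-methoxy-2,4-bis(trimethylsilyloxy)buta-1,3-dien-1-yl]oxy}-6-[1-(trimethylsilyloxy)pent-1-en-1-yl]benzoate | CCCC=C(O[Si](C)(C)C)c1cc(OC)cc(O/C=C(/C=C(OC)O[Si](C)(C)C)O[Si](C)(C)C)c1C(=O)OC | intermediate
10 | oct-2-ynoic acid | CCCCCC#CC(=O)O | starting material
11 | benzyl oct-2-ynoate | CCCCCC#CC(=O)OCc1ccccc1 | intermediate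
12 | benzyl 6-methoxy-3-{5-methoxy-2-(methoxycarbonyl)-3-[1-(trimethylsilyloxy)pent-1-en-1-yl]phenoxy}-2-pentyl-4,6-bis(trimethylsilyloxy)cyclohexa-1,4-diene-1-carboxylate (diastereomer mixture, not isolated) | CCCCCC1=C(C(=O)OCc2ccccc2)C(OC)(O[Si](C)(C)C)C=C(O[Si](C)(C)C)C1Oc1cc(OC)cc(C(O[Si](C)(C)C)=CCCC)c1C(=O)OC | intermediate
13 | benzyl 2,4-dihydroxy-5-[5-methoxy-2-(methoxycarbonyl)-3-pentanoylphenoxy]-6-pentylbenzoate | CCCCCc1c(Oc2cc(OC)cc(C(=O)CCCC)c2C(=O)OC)c(O)cc(O)c1C(=O)OCc1ccccc1 | intermediate
14 | 2,4-dihydroxy-5-[5-methoxy-2-(methoxycarbonyl)-3-pentanoylphenoxy]-6-pentylbenzoic acid | CCCCCc1c(Oc2cc(OC)cc(C(=O)CCCC)c2C(=O)OC)c(O)cc(O)c1C(=O)O | target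

**Count**
Total steps: 10. Longest linear sequence: 9 steps (steps 1–7, 9, 10 from compound 1); step 8 is a one-step side branch.

**Steps most likely to fail**

Step 9. The internal, alkyl-substituted ynoate is a weak dienophile, so the cycloaddition may be outrun by thermal decomposition or adventitious desilylation of the diene. Fallback, from 9 back to 13: the 2π partner is changed to the more reactive allenic ester. Hexanoyl chloride, Et3N and benzyl (triphenylphosphoranylidene)acetate (Wittig reaction of the ketene formed in situ, CH2Cl2, 0 °C to rt) would give benzyl octa-2,3-dienoate F1. Its ester-conjugated double bond should add to 9 at 20–60 °C with the same regiochemistry (nucleophilic diene terminus to the central allene carbon), giving the 2-pentylidene cyclohexene cycloadduct F2. The 1 M HCl/THF work-up then expels methanol, removes the silyl groups and moves the exocyclic double bond into the ring, which should give 13.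

Step 7. The γ-deprotonation may stay incomplete under soft enolisation, the triflate-activated ketone may be captured by the neighbouring ester carbonyl, or the enol silylation may deliver the unreactive diene geometry. Fallback, from 6 back to 13: the ketone is masked conventionally before the ether is made and the diene is built by stepwise hard enolisation.
- 6 with 1,2-bis(trimethylsilyloxy)ethane and catalytic TMSOTf (CH2Cl2, −78 to −20 °C; K2CO3/MeOH to free the phenol) would give methyl 2-(2-butyl-1,3-dioxolan-2-yl)-6-hydroxy-4-methoxybenzoate F3.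
- Alkylation with 7 as in step 6 gives methyl 2-(2-butyl-1,3-dioxolan-2-yl)-4-methoxy-6-(4-methoxy-2,4-dioxobutoxy)benzoate F4.
- Me3SiCl/Et3N gives the 3-(trimethylsilyloxy)but-2-enoate F5.
- LDA at −78 °C with Me3SiCl already present gives the dioxolane-protected bis(silyloxy)diene F6.
- Heating with 11 as in step 9 gives the dioxolane cycloadduct F7, and mild acid gives the dioxolane-protected benzyl resorcylate F8.
- 2 M HCl/THF removes the dioxolane and returns 13.

Step 6. Base-induced self-condensation of the chloroacetoacetate may compete with the slow alkylation of the hydrogen-bonded, ortho-substituted phenoxide. Fallback, from 6 back to 8: the electrophile is changed to an enol-ether-masked one that has no acidic methylene. Alkylation of 6 with methyl (E)-4-bromo-3-methoxybut-2-enoate (K2CO3, acetone, reflux) would give methyl 2-{[(2E)-2,4-dimethoxy-4-oxobut-2-en-1-yl]oxy}-4-methoxy-6-pentanoylbenzoate F9. Brief 1 M HCl/THF hydrolysis of the enol ether returns 8.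

**Further compounds**
F1 | step 9 | benzyl octa-2,3-dienoate (racemic) | CCCCC=C=CC(=O)OCc1ccccc1
F2 | step 9 | benzyl 6-methoxy-3-{5-methoxy-2-(methoxycarbonyl)-3-[1-(trimethylsilyloxy)pent-1-en-1-yl]phenoxy}-2-pentylidene-4,6-bis(trimethylsilyloxy)cyclohex-4-ene-1-carboxylate | CCCCC=C1C(C(=O)OCc2ccccc2)C(OC)(O[Si](C)(C)C)C=C(O[Si](C)(C)C)C1Oc1cc(OC)cc(C(O[Si](C)(C)C)=CCCC)c1C(=O)OC
F3 | step 7 | methyl 2-(2-butyl-1,3-dioxolan-2-yl)-6-hydroxy-4-methoxybenzoate | CCCCC1(OCCO1)c1cc(OC)cc(O)c1C(=O)OC
F4 | step 7 | methyl 2-(2-butyl-1,3-dioxolan-2-yl)-4-methoxy-6-(4-methoxy-2,4-dioxobutoxy)benzoate | CCCCC1(OCCO1)c1cc(OC)cc(OCC(=O)CC(=O)OC)c1C(=O)OC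
F5 | step 7 | methyl 2-(2-butyl-1,3-dioxolan-2-yl)-4-methoxy-6-{[4-methoxy-4-oxo-2-(trimethylsilyloxy)but-2-en-1-yl]oxy}benzoate | CCCCC1(OCCO1)c1cc(OC)cc(OCC(O[Si](C)(C)C)=CC(=O)OC)c1C(=O)OC
F6 | step 7 | methyl 2-(2-butyl-1,3-dioxolan-2-yl)-4-methoxy-6-{[(1Z)-4-methoxy-2,4-bis(trimethylsilyloxy)buta-1,3-dien-1-yl]oxy}benzoate | CCCCC1(OCCO1)c1cc(OC)cc(O/C=C(/C=C(OC)O[Si](C)(C)C)O[Si](C)(C)C)c1C(=O)OC
F7 | step 7 | benzyl 3-[3-(2-butyl-1,3-dioxolan-2-yl)-5-methoxy-2-(methoxycarbonyl)phenoxy]-6-methoxy-2-pentyl-4,6-bis(trimethylsilyloxy)cyclohexa-1,4-diene-1-carboxylate | CCCCCC1=C(C(=O)OCc2ccccc2)C(OC)(O[Si](C)(C)C)C=C(O[Si](C)(C)C)C1Oc1cc(OC)cc(C2(CCCC)OCCO2)c1C(=O)OC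
F8 | step 7 | benzyl 5-[3-(2-butyl-1,3-dioxolan-2-yl)-5-methoxy-2-(methoxycarbonyl)phenoxy]-2,4-dihydroxy-6-pentylbenzoate | CCCCCc1c(Oc2cc(OC)cc(C3(CCCC)OCCO3)c2C(=O)OC)c(O)cc(O)c1C(=O)OCc1ccccc1
F9 | step 6 | methyl 2-{[(2E)-2,4-dimethoxy-4-oxobut-2-en-1-yl]oxy}-4-methoxy-6-pentanoylbenzoate | CCCCC(=O)c1cc(OC)cc(OC/C(OC)=C\C(=O)OC)c1C(=O)OC
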